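## Retrosynthetic overview

1. Target 19 ⇒ ω‑hydroxy α‑methylene paraconic acid 16: the last step acetylates the alcohol and moves the exocyclic C=C into the ring (the classical protolichesterinic → lichesterinic acid change).
2. 16 ⇒ PMB ether 15 ⇒ trans‑paraconic acid 12, by α‑methylenation (Stiles carboxylation, then decarboxylative Mannich reaction).
3. 12 ⇒ aldol adduct 9: the key C–C bond (carbinol carbon to α‑carbon, ring C2–C3) comes from an intermolecular Evans boron aldol of succinyl imide 6 with aldehyde 3. This step sets the only stereocentre that survives, as R.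
4. There is one ring: the γ‑lactone closes directly after the aldol (step 5) and becomes the butenolide in the final step.
5. Fragments: 3 from 1,14‑tetradecanediol; 6 from (S)‑4‑benzyl‑2‑oxazolidinone and methyl succinyl chloride.

Assumption: 1,14‑tetradecanediol is bought as such; PMB = 4‑methoxybenzyl; the target stereocentre reads as (R) from the SMILES.

## Route

Step 1
Reactants: 1 tetradecane‑1,14‑diol
Product: 2 14‑[(4‑methoxybenzyl)oxy]tetradecan‑1‑ol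
Conditions: NaH (1.0 equiv), THF–DMF, 0 °C → rt; PMBCl (1.0 equiv), Bu4NI (cat.), rt → 50 °C; 1 in 3‑fold excess (recovered)
Reagents that add atoms: 4‑methoxybenzyl chloride, COc1ccc(CCl)cc1
Why: Williamson etherification of the mono‑alkoxide, where excess diol suppresses the bis‑ether and the three components separate easily on silica.

Step 2
Reactants: 2 14‑[(4‑methoxybenzyl)oxy]tetradecan‑1‑ol
Product: 3 14‑[(4‑methoxybenzyl)oxy]tetradecanal
Conditions: PhI(OAc)2 (1.1 equiv), TEMPO (10 mol%), CH2Cl2, rt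
Reagents that add atoms: none
Why: TEMPO/oxoammonium oxidation of a primary alcohol stops cleanly at the aldehyde under anhydrous conditions and leaves the PMB ether untouched.

Step 3
Reactants: 4 (4S)‑4‑benzyl‑1,3‑oxazolidin‑2‑one; 5 methyl 4‑chloro‑4‑oxobutanoate
Product: 6 methyl 4‑[(4S)‑4‑benzyl‑2‑oxo‑1,3‑oxazolidin‑3‑yl]‑4‑oxobutanoate
Conditions: n‑BuLi (1.0 equiv), THF, −78 °C; then 5, −78 → 0 °C
Reagents that add atoms: none
Why: N‑acylation of the lithiated oxazolidinone, in which the acid chloride reacts far faster than the methyl ester at −78 °C.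

Step 4
Reactants: 6 methyl 4‑[(4S)‑4‑benzyl‑2‑oxo‑1,3‑oxazolidin‑3‑yl]‑4‑oxobutanoate; 3 14‑[(4‑methoxybenzyl)oxy]tetradecanal
Product: 9 methyl (3S,4R)‑3‑{[(4S)‑4‑benzyl‑2‑oxo‑1,3‑oxazolidin‑3‑yl]carbonyl}‑4‑hydroxy‑17‑[(4‑methoxybenzyl)oxy]heptadecanoate, via Z‑dibutylboron enolate 7 (not isolated), via dibutylboron aldolate 8 (not isolated)
Conditions: 6 (1.2 equiv), Bu2BOTf (1.3 equiv), i‑Pr2NEt (1.5 equiv), CH2Cl2, −78 → 0 °C; 3, −78 → 0 °C; pH 7 buffer, MeOH, 30% H2O2, 0 °C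
Reagents that add atoms: dibutylboron triflate, CCCCB(CCCC)OS(=O)(=O)C(F)(F)F (its Bu2B group is carried only in 7 and 8 and is removed in the work‑up; 9 gains nothing but hydrogen)
Why: Evans boron syn‑aldol, in which Bu2BOTf/i‑Pr2NEt enolises only the imide to the Z‑enolate and the Zimmerman–Traxler chair, with the benzyl group blocking one enolate face, gives the (3S,4R) "Evans syn" adduct, so the carbinol carbon (the one stereocentre kept in the target) is set as R.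

Step 5
Reactants: 9 methyl (3S,4R)‑3‑{[(4S)‑4‑benzyl‑2‑oxo‑1,3‑oxazolidin‑3‑yl]carbonyl}‑4‑hydroxy‑17‑[(4‑methoxybenzyl)oxy]heptadecanoate
Product: 10 (4S)‑4‑benzyl‑3‑{[(2R,3S)‑2‑{13‑[(4‑methoxybenzyl)oxy]tridecyl}‑5‑oxooxolan‑3‑yl]carbonyl}‑1,3‑oxazolidin‑2‑one
Conditions: p‑TsOH·H2O (5 mol%), CH2Cl2, rt
Reagents that add atoms: none
Why: acid‑catalysed lactonisation (intramolecular transesterification, 5‑exo) of the γ‑hydroxy ester, which does not break the C–O bond at the carbinol and so keeps its R configuration (syn aldol gives the trans lactone; material that lactonised already in step 4 is the same compound).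

Step 6
Reactants: 10 (4S)‑4‑benzyl‑3‑{[(2R,3S)‑2‑{13‑[(4‑methoxybenzyl)oxy]tridecyl}‑5‑oxooxolan‑3‑yl]carbonyl}‑1,3‑oxazolidin‑2‑one
Product: 12 (2R,3S)‑2‑{13‑[(4‑methoxybenzyl)oxy]tridecyl}‑5‑oxooxolane‑3‑carboxylic acid, via peroxy acid 11 (not isolated)
Conditions: LiOH·H2O (2 equiv), 30% H2O2 (5 equiv), THF–H2O 3:1, 0 °C; aq. Na2SO3; 1 M HCl to pH 2
Reagents that add atoms: hydrogen peroxide, OO (one oxygen stays in the CO2H group)
Why: Evans LiOOH cleavage attacks the exocyclic imide carbonyl selectively, sulfite reduces the peroxy acid, and any lactone opened by base recloses on acidification, with C2 untouched.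

Step 7
Reactants: 12 (2R,3S)‑2‑{13‑[(4‑methoxybenzyl)oxy]tridecyl}‑5‑oxooxolane‑3‑carboxylic acid
Product: 13 (2R,3S,4R)‑2‑{13‑[(4‑methoxybenzyl)oxy]tridecyl}‑5‑oxooxolane‑3,4‑dicarboxylic acid (used crude; C4 is a labile malonate‑type centre)
Conditions: MeOMgOCO2Me (2 M in DMF, large excess), 135 °C, 48–60 h; cold 2 M HCl, extraction
Reagents that add atoms: methyl magnesium carbonate (Stiles reagent), COC(=O)O[Mg]OC
Why: Stiles carboxylation of the lactone α‑CH2 is driven by formation of the magnesium chelate of the malonate‑type product, while the C3 carboxylate protects against β‑elimination and the PMB ether is inert to base.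

Step 8
Reactants: 13 (2R,3S,4R)‑2‑{13‑[(4‑methoxybenzyl)oxy]tridecyl}‑5‑oxooxolane‑3,4‑dicarboxylic acid
Product: 15 (2R,3S)‑2‑{13‑[(4‑methoxybenzyl)oxy]tridecyl}‑4‑methylidene‑5‑oxooxolane‑3‑carboxylic acid, via Mannich base 14 (not isolated)
Conditions: 37% aq. HCHO, PhNHMe, NaOAc, AcOH, rt, 2–3 h
Reagents that add atoms: formaldehyde, C=O (its CH2 stays); N‑methylaniline, CNc1ccccc1 (carried only in 14 and released again)
Why: decarboxylative Mannich methylenation, in which the iminium ion is captured by the malonic‑acid‑type α‑carbon and the Mannich base loses CO2 and amine to give the α‑methylene lactone without touching C2.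

Step 9
Reactants: 15 (2R,3S)‑2‑{13‑[(4‑methoxybenzyl)oxy]tridecyl}‑4‑methylidene‑5‑oxooxolane‑3‑carboxylic acid
Product: 16 (2R,3S)‑2‑(13‑hydroxytridecyl)‑4‑methylidene‑5‑oxooxolane‑3‑carboxylic acid
Conditions: DDQ (1.3 equiv), CH2Cl2–pH 7 buffer 10:1, 0 °C → rt
Reagents that add atoms: none
Why: oxidative PMB‑ether cleavage by DDQ (benzylic hydride abstraction, then hydrolysis of the oxocarbenium ion) is neutral and spares the electron‑poor alkene, the lactone and the acid.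

Step 10
Reactants: 16 (2R,3S)‑2‑(13‑hydroxytridecyl)‑4‑methylidene‑5‑oxooxolane‑3‑carboxylic acid
Product: 19 (2R)‑2‑[13‑(acetyloxy)tridecyl]‑4‑methyl‑5‑oxo‑2,5‑dihydrofuran‑3‑carboxylic acid, via exo‑methylene mixed anhydride 17 (not isolated), via butenolide mixed anhydride 18 (not isolated)
Conditions: Ac2O (neat), 120–140 °C, 1–2 h; evaporate; THF–H2O, rt
Reagents that add atoms: acetic anhydride, CC(=O)OC(C)=O
Why: Ac2O acetylates the primary alcohol and turns the acid into a mixed anhydride whose allylic C3–H enolises, so a 1,3‑prototropic shift carries the exocyclic C=C into the tetrasubstituted, doubly conjugated ring position (the classical protolichesterinic → lichesterinic isomerisation, recalled from the older lichen‑acid literature rather than checked here) before water frees the acid, leaving the R centre at C2 unchanged.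

## Compound list

1 | tetradecane‑1,14‑diol | OCCCCCCCCCCCCCCO | starting material
2 | 14‑[(4‑methoxybenzyl)oxy]tetradecan‑1‑ol | COc1ccc(COCCCCCCCCCCCCCCO)cc1 | intermediate
3 | 14‑[(4‑methoxybenzyl)oxy]tetradecanal | COc1ccc(COCCCCCCCCCCCCCC=O)cc1 | intermediate
4 | (4S)‑4‑benzyl‑1,3‑oxazolidin‑2‑one | O=C1N[C@@H](Cc2ccccc2)CO1 | starting material
5 | methyl 4‑chloro‑4‑oxobutanoate (methyl succinyl chloride) | COC(=O)CCC(=O)Cl | starting material
6 | methyl 4‑[(4S)‑4‑benzyl‑2‑oxo‑1,3‑oxazolidin‑3‑yl]‑4‑oxobutanoate | COC(=O)CCC(=O)N1C(=O)OC[C@@H]1Cc1ccccc1 | intermediate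
7 | methyl (3Z)‑4‑[(4S)‑4‑benzyl‑2‑oxo‑1,3‑oxazolidin‑3‑yl]‑4‑[(dibutylboranyl)oxy]but‑3‑enoate (Z‑boron enolate of 6, not isolated) | COC(=O)C/C=C(\OB(CCCC)CCCC)N1C(=O)OC[C@@H]1Cc1ccccc1 | intermediate
8 | O‑dibutylboranyl derivative of 9 (boron aldolate, not isolated) | COC(=O)C[C@H](C(=O)N1C(=O)OC[C@@H]1Cc1ccccc1)[C@H](OB(CCCC)CCCC)CCCCCCCCCCCCCOCc1ccc(OC)cc1 | intermediate
9 | methyl (3S,4R)‑3‑{[(4S)‑4‑benzyl‑2‑oxo‑1,3‑oxazolidin‑3‑yl]carbonyl}‑4‑hydroxy‑17‑[(4‑methoxybenzyl)oxy]heptadecanoate | COC(=O)C[C@H](C(=O)N1C(=O)OC[C@@H]1Cc1ccccc1)[C@H](O)CCCCCCCCCCCCCOCc1ccc(OC)cc1 | intermediate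
10 | (4S)‑4‑benzyl‑3‑{[(2R,3S)‑2‑{13‑[(4‑methoxybenzyl)oxy]tridecyl}‑5‑oxooxolan‑3‑yl]carbonyl}‑1,3‑oxazolidin‑2‑one (trans lactone) | O=C1C[C@H](C(=O)N2C(=O)OC[C@@H]2Cc2ccccc2)[C@@H](CCCCCCCCCCCCCOCc2ccc(OC)cc2)O1 | intermediate
11 | (2R,3S)‑2‑{13‑[(4‑methoxybenzyl)oxy]tridecyl}‑5‑oxooxolane‑3‑carboperoxoic acid (not isolated) | O=C1C[C@H](C(=O)OO)[C@@H](CCCCCCCCCCCCCOCc2ccc(OC)cc2)O1 | intermediate
12 | (2R,3S)‑2‑{13‑[(4‑methoxybenzyl)oxy]tridecyl}‑5‑oxooxolane‑3‑carboxylic acid | O=C1C[C@H](C(=O)O)[C@@H](CCCCCCCCCCCCCOCc2ccc(OC)cc2)O1 | intermediate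
13 | (2R,3S,4R)‑2‑{13‑[(4‑methoxybenzyl)oxy]tridecyl}‑5‑oxooxolane‑3,4‑dicarboxylic acid (all‑trans drawn; C4 epimerisable) | O=C1[C@@H](C(=O)O)[C@H](C(=O)O)[C@@H](CCCCCCCCCCCCCOCc2ccc(OC)cc2)O1 | intermediate
14 | (2R,3S)‑2‑{13‑[(4‑methoxybenzyl)oxy]tridecyl}‑4‑{[methyl(phenyl)amino]methyl}‑5‑oxooxolane‑3,4‑dicarboxylic acid (Mannich base, C4 not controlled, not isolated) | O=C1C(CN(C)c2ccccc2)(C(=O)O)[C@H](C(=O)O)[C@@H](CCCCCCCCCCCCCOCc2ccc(OC)cc2)O1 | intermediate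
15 | (2R,3S)‑2‑{13‑[(4‑methoxybenzyl)oxy]tridecyl}‑4‑methylidene‑5‑oxooxolane‑3‑carboxylic acid | O=C1C(=C)[C@H](C(=O)O)[C@@H](CCCCCCCCCCCCCOCc2ccc(OC)cc2)O1 | intermediate
16 | (2R,3S)‑2‑(13‑hydroxytridecyl)‑4‑methylidene‑5‑oxooxolane‑3‑carboxylic acid | O=C1C(=C)[C@H](C(=O)O)[C@@H](CCCCCCCCCCCCCO)O1 | intermediate
17 | acetic (2R,3S)‑2‑[13‑(acetyloxy)tridecyl]‑4‑methylidene‑5‑oxooxolane‑3‑carboxylic anhydride (not isolated) | O=C1C(=C)[C@H](C(=O)OC(C)=O)[C@@H](CCCCCCCCCCCCCOC(C)=O)O1 | intermediate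
18 | acetic (2R)‑2‑[13‑(acetyloxy)tridecyl]‑4‑methyl‑5‑oxo‑2,5‑dihydrofuran‑3‑carboxylic anhydride (not isolated) | CC(=O)OCCCCCCCCCCCCC[C@H]1OC(=O)C(C)=C1C(=O)OC(C)=O | intermediate
19 | (2R)‑2‑[13‑(acetyloxy)tridecyl]‑4‑methyl‑5‑oxo‑2,5‑dihydrofuran‑3‑carboxylic acid | CC(=O)OCCCCCCCCCCCCC[C@H]1OC(=O)C(C)=C1C(=O)O | target

## Step count and risks

Total steps: 10. Longest linear sequence: 9 (steps 1, 2, 4, 5, 6, 7, 8, 9, 10); the imide branch (step 3) joins at step 4.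

Three steps most likely to fail:

(i) Step 4, the aldol of the ester‑bearing imide. The risks are competing ester enolisation or self‑condensation and a lower syn ratio. The fallback sets out from 3 (with auxiliary 4) and comes back to the route at 10. It keeps the boron aldol but masks the carboxymethyl arm as an allyl group. Lithiated 4 is acylated with pent‑4‑enoyl chloride to (4S)‑4‑benzyl‑3‑(pent‑4‑enoyl)‑1,3‑oxazolidin‑2‑one F1. The Bu2BOTf/i‑Pr2NEt aldol of F1 with 3 gives the Evans syn adduct (4S)‑4‑benzyl‑3‑[(2S,3R)‑3‑hydroxy‑16‑[(4‑methoxybenzyl)oxy]‑2‑(prop‑2‑en‑1‑yl)hexadecanoyl]‑1,3‑oxazolidin‑2‑one F2. Lemieux–Johnson cleavage of the terminal alkene (OsO4 cat., NaIO4, 2,6‑lutidine, dioxane–H2O) gives an aldehyde that closes on the hydroxyl to the lactol (4S)‑4‑benzyl‑3‑{[(2R,3S)‑5‑hydroxy‑2‑{13‑[(4‑methoxybenzyl)oxy]tridecyl}oxolan‑3‑yl]carbonyl}‑1,3‑oxazolidin‑2‑one F3. TEMPO/PhI(OAc)2 oxidation of F3 gives lactone 10.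

(ii) Step 7, the Stiles carboxylation. The risks are the long heating, incomplete conversion and a sensitive crude diacid. The fallback sets out from 12 and comes back at 15, bypassing 13 and 14. The dianion of 12 (LiHMDS 2.2 equiv, THF, −78 °C) is aminomethylated with Eschenmoser's salt to (2R,3S,4R)‑4‑[(dimethylamino)methyl]‑2‑{13‑[(4‑methoxybenzyl)oxy]tridecyl}‑5‑oxooxolane‑3‑carboxylic acid F4. N‑oxidation (mCPBA, NaHCO3, CH2Cl2, 0 °C) gives the amine oxide (2R,3S,4R)‑4‑[(dimethyloxidoazaniumyl)methyl]‑2‑{13‑[(4‑methoxybenzyl)oxy]tridecyl}‑5‑oxooxolane‑3‑carboxylic acid F5. F5 undergoes Cope elimination on warming to rt and gives 15 directly.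

(iii) Step 10, the combined acetylation and exo‑to‑endo isomerisation. The risks are incomplete isomerisation and some erosion of ee through the acidic γ‑H of the butenolide at high temperature, so ee should be checked by chiral HPLC. The fallback sets out from 16 and comes back at 19. The alkene is first moved by metal‑hydride catalysis without base (RhCl3·3H2O 5 mol%, EtOH, 75 °C) to give (2R)‑2‑(13‑hydroxytridecyl)‑4‑methyl‑5‑oxo‑2,5‑dihydrofuran‑3‑carboxylic acid F6. The alcohol is then acetylated cold (Ac2O, pyridine, CH2Cl2, 0 °C → rt, aqueous work‑up) to give 19.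

## Further compounds

F1 | step 4 | (4S)‑4‑benzyl‑3‑(pent‑4‑enoyl)‑1,3‑oxazolidin‑2‑one | C=CCCC(=O)N1C(=O)OC[C@@H]1Cc1ccccc1
F2 | step 4 | (4S)‑4‑benzyl‑3‑[(2S,3R)‑3‑hydroxy‑16‑[(4‑methoxybenzyl)oxy]‑2‑(prop‑2‑en‑1‑yl)hexadecanoyl]‑1,3‑oxazolidin‑2‑one | C=CC[C@H](C(=O)N1C(=O)OC[C@@H]1Cc1ccccc1)[C@H](O)CCCCCCCCCCCCCOCc1ccc(OC)cc1
F3 | step 4 | (4S)‑4‑benzyl‑3‑{[(2R,3S)‑5‑hydroxy‑2‑{13‑[(4‑methoxybenzyl)oxy]tridecyl}oxolan‑3‑yl]carbonyl}‑1,3‑oxazolidin‑2‑one (lactol, anomer mixture) | OC1C[C@H](C(=O)N2C(=O)OC[C@@H]2Cc2ccccc2)[C@@H](CCCCCCCCCCCCCOCc2ccc(OC)cc2)O1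
F4 | step 7 | (2R,3S,4R)‑4‑[(dimethylamino)methyl]‑2‑{13‑[(4‑methoxybenzyl)oxy]tridecyl}‑5‑oxooxolane‑3‑carboxylic acid | O=C1[C@@H](CN(C)C)[C@H](C(=O)O)[C@@H](CCCCCCCCCCCCCOCc2ccc(OC)cc2)O1
F5 | step 7 | (2R,3S,4R)‑4‑[(dimethyloxidoazaniumyl)methyl]‑2‑{13‑[(4‑methoxybenzyl)oxy]tridecyl}‑5‑oxooxolane‑3‑carboxylic acid (N‑oxide of F4) | O=C1[C@@H](C[N+](C)(C)[O-])[C@H](C(=O)O)[C@@H](CCCCCCCCCCCCCOCc2ccc(OC)cc2)O1
F6 | step 10 | (2R)‑2‑(13‑hydroxytridecyl)‑4‑methyl‑5‑oxo‑2,5‑dihydrofuran‑3‑carboxylic acid | OCCCCCCCCCCCCC[C@H]1OC(=O)C(C)=C1C(=O)O
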